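**Plan**

1. Numbering (isochromene): C1H2, O2, C3 (bears the chain C9–C15), C4, C4a, C5 (Cl), C6 (C=O), C7 (CH3, OH), C8 (OH), C8a (H). Ring A is the carbocycle, ring B the pyran.
2. Enabling feature: rings A and B share one conjugated diene, C5=C4a in ring A and C4=C3 in ring B, joined at the fusion carbon C4a, whose neighbour C8a is sp3. A 1,3-diene straddling two fused rings in this way is what an ene–yne–ene metathesis produces when the alkyne hangs from the branch carbon C8a.
3. Retrosynthetic cuts: C5–Cl and the C6 carbonyl first; then C4a=C5 and C3=C4 together (both rings, one metathesis cascade); then the C3=CH2 enol ether (ester methylenation), C9=C10 (Horner–Wadsworth–Emmons), the C1–O acyl bond, and C8–C8a (propargylation of a C8 aldehyde).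
4. Forward order: the C5–C8 chain is built first; C8a with C1 and the C4a≡C4 alkyne is added in one C–C bond formation; the side chain is joined at O2/C3; one ruthenium cascade closes ring A and then ring B; oxidation, chlorination and deprotection finish.
5. Stereochemistry: C7 from a Sharpless kinetic resolution (C6 is set with it and erased at the ketone stage). C8a from an (R)-propargylic mesylate made by Noyori transfer hydrogenation. C8 from the anti selectivity of the allenylzinc addition, reinforced by Felkin control from C7. C13/C14 from ethyl (S)-3-hydroxybutanoate by Fráter–Seebach methylation. Both chain alkenes are set E by Wittig-type olefinations.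

Key step: step 21

Remark: atom labels C1–C15 used below are those of the target; the C6 carbinol is carried as a single (S)-configured silyl ether whose configuration disappears on oxidation, and compounds 9, 10, 18 and 25 are taken as purchased.

**Route**

Step 1
Reactants: 1 methacrolein; 2 vinylmagnesium bromide
Product: 3 rac-2-methylpenta-1,4-dien-3-ol
Conditions: THF, −78 to 0 °C; aq NH4Cl
Reagents that add atoms: none
Why: Grignard 1,2-addition to the aldehyde should give the bis-allylic alcohol in which the carbinol carbon is the future C6, the vinyl group the future C5 and the isopropenyl group the future C7 with its methyl and C8.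

Step 2
Reactants: 3 rac-2-methylpenta-1,4-dien-3-ol
Product: 4 (1S)-1-[(2R)-2-methyloxiran-2-yl]prop-2-en-1-ol
Conditions: Ti(OiPr)4 (10 mol %), L-(+)-diisopropyl tartrate (12 mol %), t-BuOOH (0.45 equiv), 4 Å MS, CH2Cl2, −20 °C
Reagents that add atoms: tert-butyl hydroperoxide CC(C)(C)OO
Why: Sharpless kinetic resolution, in which the L-(+)-tartrate titanium catalyst should epoxidise only the (S)-alcohol, at its more electron-rich 1,1-disubstituted alkene and from the face that gives the erythro epoxy alcohol, so that C7 is set as R and C6 is left as one S carbinol while the (R)-alcohol stays unchanged and is separated.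

Step 3
Reactants: 4 (1S)-1-[(2R)-2-methyloxiran-2-yl]prop-2-en-1-ol
Product: 5 TIPS ether of epoxy alcohol 4
Conditions: i-Pr3SiOTf, 2,6-lutidine, CH2Cl2, −78 °C
Reagents that add atoms: triisopropylsilyl trifluoromethanesulfonate CC(C)[Si](C(C)C)(C(C)C)OS(=O)(=O)C(F)(F)F
Why: Silylation of the secondary alcohol at low temperature should leave the epoxide intact, and the bulky TIPS group is chosen because it should neither migrate nor cleave under the hydroxide of the next step.

Step 4
Reactants: 5 TIPS ether of epoxy alcohol 4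
Product: 6 (2R,3S)-2-methyl-3-[(triisopropylsilyl)oxy]pent-4-ene-1,2-diol
Conditions: KOH, DMSO–H2O, 70 °C
Reagents that add atoms: water O
Why: Base-mediated SN2 opening of the 2,2-disubstituted epoxide by hydroxide at its CH2 terminus (C8) should give the primary/tertiary diol with the C7–O bond and its configuration untouched.

Step 5
Reactants: 6 (2R,3S)-2-methyl-3-[(triisopropylsilyl)oxy]pent-4-ene-1,2-diol
Product: 7 bis-TMS ether of diol 6
Conditions: Me3SiOTf, Et3N, CH2Cl2, 0 °C
Reagents that add atoms: trimethylsilyl trifluoromethanesulfonate C[Si](C)(C)OS(=O)(=O)C(F)(F)F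
Why: Exhaustive silylation with the silyl triflate should cap both the primary and the hindered tertiary hydroxyl as trimethylsilyl ethers.

Step 6
Reactants: 7 bis-TMS ether of diol 6
Product: 8 (2S,3S)-2-methyl-3-[(triisopropylsilyl)oxy]-2-[(trimethylsilyl)oxy]pent-4-enal
Conditions: (COCl)2, DMSO, CH2Cl2, −78 to −40 °C; Et3N
Reagents that add atoms: none
Why: Swern oxidation acting directly on the primary trimethylsilyl ether should give the non-enolisable C8 aldehyde, because only the unhindered primary silyl ether is exchanged by the chlorosulfonium salt and the tertiary silyl ether at C7 has no carbinol hydrogen.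

Step 7
Reactants: 9 2-[(tert-butyldimethylsilyl)oxy]-N-methoxy-N-methylacetamide; 10 lithium (trimethylsilyl)acetylide
Product: 11 1-[(tert-butyldimethylsilyl)oxy]-4-(trimethylsilyl)but-3-yn-2-one
Conditions: THF, −78 to 0 °C; aq NH4Cl
Reagents that add atoms: none
Why: Weinreb ketone synthesis, in which the chelated tetrahedral adduct should prevent a second addition of the acetylide.

Step 8
Reactants: 11 1-[(tert-butyldimethylsilyl)oxy]-4-(trimethylsilyl)but-3-yn-2-one
Product: 12 (2R)-1-[(tert-butyldimethylsilyl)oxy]-4-(trimethylsilyl)but-3-yn-2-ol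
Conditions: Ru[(S,S)-TsDPEN](p-cymene) (2 mol %), i-PrOH, rt
Reagents that add atoms: none
Why: Noyori asymmetric transfer hydrogenation of an alkynyl ketone, in which the (S,S)-catalyst should deliver hydride to the face that places the alkyne where an aryl group normally sits and so gives the (R)-carbinol.

Step 9
Reactants: 12 (2R)-1-[(tert-butyldimethylsilyl)oxy]-4-(trimethylsilyl)but-3-yn-2-ol
Product: 13 (2R)-1-[(tert-butyldimethylsilyl)oxy]-4-(trimethylsilyl)but-3-yn-2-yl methanesulfonate
Conditions: MsCl, Et3N, CH2Cl2, −78 °C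
Reagents that add atoms: methanesulfonyl chloride CS(=O)(=O)Cl
Why: Sulfonylation at oxygen with retention should give the propargylic mesylate, which is used without purification.

Step 10
Reactants: 8 (2S,3S)-2-methyl-3-[(triisopropylsilyl)oxy]-2-[(trimethylsilyl)oxy]pent-4-enal; 13 (2R)-1-[(tert-butyldimethylsilyl)oxy]-4-(trimethylsilyl)but-3-yn-2-yl methanesulfonate
Product: 15 anti homopropargylic alcohol (C5–C8a chain with C1 and the silylated C4a≡C4 alkyne), via ethyl allenylzinc 14 (not isolated)
Conditions: Pd(OAc)2 (5 mol %), PPh3 (5 mol %), Et2Zn (3 equiv), THF, −78 to −20 °C; aq NH4Cl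
Reagents that add atoms: none
Why: Marshall propargylation, in which zerovalent palladium should displace the mesylate in an anti SN2′ sense, transmetalation with Et2Zn gives the (M)-allenylzinc 14, and this adds to the aldehyde through a cyclic SE2′ transition state, so that C8a (S) arises from the (R)-mesylate with net inversion and C8 (R) from the anti preference of the addition, which coincides with polar Felkin–Anh attack opposite the C7 silyloxy group.

Step 11
Reactants: 15 anti homopropargylic alcohol
Product: 16 C7/C8 acetonide with C1–OTBS and the silylated alkyne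
Conditions: Me2C(OMe)2, PPTS, CH2Cl2, rt
Reagents that add atoms: 2,2-dimethoxypropane COC(C)(C)OC
Why: Acid-catalysed transketalisation should strip the labile tertiary trimethylsilyl ether and capture the vicinal C7/C8 oxygens as the five-membered acetonide, while the primary TBS ether, the secondary TIPS ether and the C-silyl alkyne persist under the mild pyridinium acid.

Step 12
Reactants: 16 C7/C8 acetonide with C1–OTBS
Product: 17 C1 primary alcohol
Conditions: HF·pyridine, pyridine, THF, 0 °C
Reagents that add atoms: none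
Why: Buffered HF·pyridine should cleave the unhindered primary TBS ether much faster than the hindered secondary TIPS ether and should leave the acetonide and the alkynylsilane alone.

Step 13
Reactants: 17 C1 primary alcohol; 18 (diethoxyphosphoryl)acetic acid
Product: 19 phosphonoacetate ester of 17
Conditions: EDC·HCl, DMAP, CH2Cl2, rt
Reagents that add atoms: none
Why: Carbodiimide (Steglich-type) esterification of the primary alcohol should form the C1–O2 acyl bond and install the phosphonate needed for the olefination.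

Step 14
Reactants: 20 ethyl (3S)-3-hydroxybutanoate
Product: 22 ethyl (2S,3S)-3-hydroxy-2-methylbutanoate, via dilithium dianion 21 (not isolated)
Conditions: LiN(iPr)2 (2.2 equiv), THF, −50 to −20 °C; MeI, HMPA, −78 to 0 °C; aq NH4Cl
Reagents that add atoms: iodomethane CI
Why: Fráter–Seebach alkylation, in which the lithium-chelated dianion 21 should be methylated on the face away from the methyl group of the alkoxide-bearing carbon to give the anti product, setting C13 from the purchased C14 centre.

Step 15
Reactants: 22 ethyl (2S,3S)-3-hydroxy-2-methylbutanoate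
Product: 23 ethyl (2S,3S)-3-[(tert-butyldimethylsilyl)oxy]-2-methylbutanoate
Conditions: t-BuMe2SiCl, imidazole, DMF, rt
Reagents that add atoms: tert-butyldimethylsilyl chloride CC(C)(C)[Si](C)(C)Cl
Why: Standard imidazole-promoted silylation should protect the C14 hydroxyl as its TBS ether.

Step 16
Reactants: 23 ethyl (2S,3S)-3-[(tert-butyldimethylsilyl)oxy]-2-methylbutanoate
Product: 24 (2S,3S)-3-[(tert-butyldimethylsilyl)oxy]-2-methylbutanal
Conditions: i-Bu2AlH, CH2Cl2, −78 °C; aq potassium sodium tartrate
Reagents that add atoms: none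
Why: Partial reduction of the ester by diisobutylaluminium hydride should stop at the aldehyde because the tetrahedral aluminium hemiacetal survives until work-up, and the alpha stereocentre should not epimerise under these non-basic conditions.

Step 17
Reactants: 24 (2S,3S)-3-[(tert-butyldimethylsilyl)oxy]-2-methylbutanal; 25 2-(triphenylphosphoranylidene)propanal
Product: 26 (2E,4R,5S)-5-[(tert-butyldimethylsilyl)oxy]-2,4-dimethylhex-2-enal
Conditions: toluene, 90 °C
Reagents that add atoms: none
Why: Wittig reaction with the stabilised formyl ylide should give the (E)-trisubstituted enal (C11=C12) through the thermodynamically preferred oxaphosphetane.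

Step 18
Reactants: 19 phosphonoacetate ester of 17; 26 (2E,4R,5S)-5-[(tert-butyldimethylsilyl)oxy]-2,4-dimethylhex-2-enal
Product: 27 (2E,4E)-dienoate ester carrying the complete side chain
Conditions: LiCl, DBU, MeCN, rt
Reagents that add atoms: none
Why: Horner–Wadsworth–Emmons olefination under Masamune–Roush conditions should form the (E)-C9=C10 bond and join the side chain to the core under base too mild to epimerise C13 or C8a.

Step 19
Reactants: 27 (2E,4E)-dienoate ester
Product: 28 C3 methylene enol ether with silylated alkyne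
Conditions: TiCl4, TMEDA, Zn, PbCl2 (cat.), CH2Br2, THF, 0 °C to rt
Reagents that add atoms: dibromomethane BrCBr
Why: Takai–Utimoto methylenation of the ester carbonyl should give the 1,1-disubstituted enol ether C3=CH2, using a reagent class that leaves alkenes alone and, with the alkyne capped by silicon, meets no acidic C–H.

Step 20
Reactants: 28 C3 methylene enol ether with silylated alkyne
Product: 29 dienyne (C5 vinyl carbinol silyl ether, C8a terminal alkyne, C3 methylene enol ether)
Conditions: K2CO3, MeOH, rt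
Reagents that add atoms: none
Why: Base-catalysed methanolysis of the alkynyl C–Si bond should free the terminal alkyne while the base-stable enol ether, silyl ethers and acetonide remain.

Step 21
Reactants: 29 dienyne
Product: 30 bicyclic dienol ether (C6–OTIPS, C7/C8 acetonide, no chlorine)
Conditions: second-generation Grubbs catalyst RuCl2(=CHPh)(PCy3)(H2IMes) (10 mol %), toluene (2 mM), 70 °C, argon
Reagents that add atoms: none
Why: Proposed new method: the ruthenium benzylidene should exchange first with the C5 vinyl group, the only monosubstituted alkene, and the resulting alkylidene adds across the C4a≡C4 alkyne with C5 bonding to the internal carbon C4a, which closes ring A in the exo mode as a six-membered ring and leaves a conjugated vinylcarbene on C4; this carbene then undergoes ring-closing metathesis with the 1,1-disubstituted enol ether C3=CH2, closing ring B as a six-membered ring (C4=C3) and releasing Ru=CH2, so that ethylene is the only by-product. The closest known reactions are the tandem ring-closing metathesis of acyclic dienynes to fused bicyclic 1,3-dienes and the ring-closing metathesis of alkenes or alkynes onto ester-derived enol ethers; joining the two in one cascade, with an enol ether as the terminating alkene, is the untested part. No stereocentre is formed, and C6, C7, C8 and C8a are already in place and untouched. The selectivities needed are initiation at C5 rather than at the hindered, electron-rich enol ether (which would give an inert alkoxy carbene) or at the internal chain alkenes, and six- rather than seven-membered closure of ring B; the substitution pattern and the tether lengths secure both, and the cis-acetonide holds the C6 and C8a arms on the same side. Should the methylidene add to the alkyne first, the resulting triene can still reach 30 by two ordinary ring closures, so the possible pathways converge on the same product.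

Step 22
Reactants: 30 bicyclic dienol ether
Product: 31 C6/C14 diol
Conditions: Bu4NF, THF, 0 °C to rt; pH 7 buffer
Reagents that add atoms: none
Why: Fluoride-mediated desilylation should remove the TIPS and TBS ethers under basic, non-ionising conditions, which matters because the C6 alcohol next to the dienol ether would ionise under acid.

Step 23
Reactants: 31 C6/C14 diol
Product: 32 C6 dienone
Conditions: MnO2, CH2Cl2, rt
Reagents that add atoms: none
Why: Activated MnO2 should oxidise only the allylic C6 alcohol to the ketone, creating the push–pull dienone, and leave the non-allylic C14 alcohol untouched.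

Step 24
Reactants: 32 C6 dienone
Product: 33 5-chloro dienone
Conditions: NCS, CH2Cl2, 0 °C
Reagents that add atoms: N-chlorosuccinimide O=C1CCC(=O)N1Cl
Why: Electrophilic chlorination of a vinylogous ester should occur at C5, the carbon alpha to the ketone and terminus of the dienol ether, because attack there gives a fully conjugated oxocarbenium ion that loses the C5 proton to restore the chromophore.

Step 25
Reactants: 33 5-chloro dienone
Product: 34 CNP0536300.1
Conditions: CF3CO2H–H2O, THF, 0 °C
Reagents that add atoms: none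
Why: Acid-catalysed hydrolysis of the acetonide should free the C7 and C8 hydroxyls, the vinylogous ester being deactivated toward protonation and C7 being quaternary so that no aromatisation pathway is open.

**Compound list**

1 | methacrolein (2-methylprop-2-enal) | CC(=C)C=O | starting material
2 | vinylmagnesium bromide | C=C[Mg]Br | starting material
3 | rac-2-methylpenta-1,4-dien-3-ol | C=CC(O)C(C)=C | intermediate
4 | (1S)-1-[(2R)-2-methyloxiran-2-yl]prop-2-en-1-ol | C=C[C@H](O)[C@@]1(C)CO1 | intermediate
5 | triisopropyl{[(1S)-1-[(2R)-2-methyloxiran-2-yl]prop-2-en-1-yl]oxy}silane | C=C[C@H](O[Si](C(C)C)(C(C)C)C(C)C)[C@@]1(C)CO1 | intermediate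
6 | (2R,3S)-2-methyl-3-[(triisopropylsilyl)oxy]pent-4-ene-1,2-diol | C=C[C@H](O[Si](C(C)C)(C(C)C)C(C)C)[C@](C)(O)CO | intermediate
7 | (2R,3S)-2-methyl-3-[(triisopropylsilyl)oxy]-1,2-bis[(trimethylsilyl)oxy]pent-4-ene | C=C[C@H](O[Si](C(C)C)(C(C)C)C(C)C)[C@](C)(O[Si](C)(C)C)CO[Si](C)(C)C | intermediate
8 | (2S,3S)-2-methyl-3-[(triisopropylsilyl)oxy]-2-[(trimethylsilyl)oxy]pent-4-enal | C=C[C@H](O[Si](C(C)C)(C(C)C)C(C)C)[C@](C)(O[Si](C)(C)C)C=O | intermediate
9 | 2-[(tert-butyldimethylsilyl)oxy]-N-methoxy-N-methylacetamide | CON(C)C(=O)CO[Si](C)(C)C(C)(C)C | starting material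
10 | lithium (trimethylsilyl)acetylide | [Li]C#C[Si](C)(C)C | starting material
11 | 1-[(tert-butyldimethylsilyl)oxy]-4-(trimethylsilyl)but-3-yn-2-one | C[Si](C)(C)C#CC(=O)CO[Si](C)(C)C(C)(C)C | intermediate
12 | (2R)-1-[(tert-butyldimethylsilyl)oxy]-4-(trimethylsilyl)but-3-yn-2-ol | C[Si](C)(C)C#C[C@@H](O)CO[Si](C)(C)C(C)(C)C | intermediate
13 | (2R)-1-[(tert-butyldimethylsilyl)oxy]-4-(trimethylsilyl)but-3-yn-2-yl methanesulfonate | C[Si](C)(C)C#C[C@@H](OS(C)(=O)=O)CO[Si](C)(C)C(C)(C)C | intermediate
14 | ethyl[(M)-4-[(tert-butyldimethylsilyl)oxy]-1-(trimethylsilyl)buta-1,2-dien-1-yl]zinc (allenylzinc formed in the flask) | CC[Zn]C([Si](C)(C)C)=[C@]=C([H])CO[Si](C)(C)C(C)(C)C | intermediate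
15 | (3S,4R,5R,6S)-6-{[(tert-butyldimethylsilyl)oxy]methyl}-4-methyl-3-[(triisopropylsilyl)oxy]-8-(trimethylsilyl)-4-[(trimethylsilyl)oxy]oct-1-en-7-yn-5-ol | C=C[C@H](O[Si](C(C)C)(C(C)C)C(C)C)[C@](C)(O[Si](C)(C)C)[C@H](O)[C@@H](C#C[Si](C)(C)C)CO[Si](C)(C)C(C)(C)C | intermediate
16 | tert-butyl({(2S)-2-[(4R,5R)-2,2,5-trimethyl-5-{(1S)-1-[(triisopropylsilyl)oxy]prop-2-en-1-yl}-1,3-dioxolan-4-yl]-4-(trimethylsilyl)but-3-yn-1-yl}oxy)dimethylsilane | C=C[C@H](O[Si](C(C)C)(C(C)C)C(C)C)[C@]1(C)OC(C)(C)O[C@@H]1[C@@H](C#C[Si](C)(C)C)CO[Si](C)(C)C(C)(C)C | intermediate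
17 | (2S)-2-[(4R,5R)-2,2,5-trimethyl-5-{(1S)-1-[(triisopropylsilyl)oxy]prop-2-en-1-yl}-1,3-dioxolan-4-yl]-4-(trimethylsilyl)but-3-yn-1-ol | C=C[C@H](O[Si](C(C)C)(C(C)C)C(C)C)[C@]1(C)OC(C)(C)O[C@@H]1[C@@H](C#C[Si](C)(C)C)CO | intermediate
18 | (diethoxyphosphoryl)acetic acid | CCOP(=O)(CC(=O)O)OCC | starting material
19 | (2S)-2-[(4R,5R)-2,2,5-trimethyl-5-{(1S)-1-[(triisopropylsilyl)oxy]prop-2-en-1-yl}-1,3-dioxolan-4-yl]-4-(trimethylsilyl)but-3-yn-1-yl (diethoxyphosphoryl)acetate | C=C[C@H](O[Si](C(C)C)(C(C)C)C(C)C)[C@]1(C)OC(C)(C)O[C@@H]1[C@@H](C#C[Si](C)(C)C)COC(=O)CP(=O)(OCC)OCC | intermediate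
20 | ethyl (3S)-3-hydroxybutanoate | CCOC(=O)C[C@H](C)O | starting material
21 | dilithium alkoxide–ester enolate of 20 (formed in the flask) | CCO/C(O[Li])=C/[C@H](C)O[Li] | intermediate
22 | ethyl (2S,3S)-3-hydroxy-2-methylbutanoate | CCOC(=O)[C@@H](C)[C@H](C)O | intermediate
23 | ethyl (2S,3S)-3-[(tert-butyldimethylsilyl)oxy]-2-methylbutanoate | CCOC(=O)[C@@H](C)[C@H](C)O[Si](C)(C)C(C)(C)C | intermediate
24 | (2S,3S)-3-[(tert-butyldimethylsilyl)oxy]-2-methylbutanal | O=C[C@@H](C)[C@H](C)O[Si](C)(C)C(C)(C)C | intermediate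
25 | 2-(triphenylphosphoranylidene)propanal | CC(C=O)=P(c1ccccc1)(c1ccccc1)c1ccccc1 | starting material
26 | (2E,4R,5S)-5-[(tert-butyldimethylsilyl)oxy]-2,4-dimethylhex-2-enal | O=C/C(C)=C/[C@@H](C)[C@H](C)O[Si](C)(C)C(C)(C)C | intermediate
27 | (2S)-2-[(4R,5R)-2,2,5-trimethyl-5-{(1S)-1-[(triisopropylsilyl)oxy]prop-2-en-1-yl}-1,3-dioxolan-4-yl]-4-(trimethylsilyl)but-3-yn-1-yl (2E,4E,6R,7S)-7-[(tert-butyldimethylsilyl)oxy]-4,6-dimethylocta-2,4-dienoate | C=C[C@H](O[Si](C(C)C)(C(C)C)C(C)C)[C@]1(C)OC(C)(C)O[C@@H]1[C@@H](C#C[Si](C)(C)C)COC(=O)/C=C/C(C)=C/[C@@H](C)[C@H](C)O[Si](C)(C)C(C)(C)C | intermediate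
28 | tert-butyl{[(2S,3R,4E,6E)-3,5-dimethyl-8-({(2S)-2-[(4R,5R)-2,2,5-trimethyl-5-{(1S)-1-[(triisopropylsilyl)oxy]prop-2-en-1-yl}-1,3-dioxolan-4-yl]-4-(trimethylsilyl)but-3-yn-1-yl}oxy)nona-4,6,8-trien-2-yl]oxy}dimethylsilane (27 with C=O replaced by C=CH2) | C=C[C@H](O[Si](C(C)C)(C(C)C)C(C)C)[C@]1(C)OC(C)(C)O[C@@H]1[C@@H](C#C[Si](C)(C)C)COC(=C)/C=C/C(C)=C/[C@@H](C)[C@H](C)O[Si](C)(C)C(C)(C)C | intermediate
29 | tert-butyl{[(2S,3R,4E,6E)-3,5-dimethyl-8-({(2S)-2-[(4R,5R)-2,2,5-trimethyl-5-{(1S)-1-[(triisopropylsilyl)oxy]prop-2-en-1-yl}-1,3-dioxolan-4-yl]but-3-yn-1-yl}oxy)nona-4,6,8-trien-2-yl]oxy}dimethylsilane (28 with terminal alkyne) | C=C[C@H](O[Si](C(C)C)(C(C)C)C(C)C)[C@]1(C)OC(C)(C)O[C@@H]1[C@@H](C#C)COC(=C)/C=C/C(C)=C/[C@@H](C)[C@H](C)O[Si](C)(C)C(C)(C)C | intermediate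
30 | (6S,7R,8R,8aS)-3-[(1E,3E,5R,6S)-6-[(tert-butyldimethylsilyl)oxy]-3,5-dimethylhepta-1,3-dien-1-yl]-7,8-(isopropylidenedioxy)-7-methyl-6-[(triisopropylsilyl)oxy]-6,7,8,8a-tetrahydro-1H-isochromene | C1(/C=C/C(C)=C/[C@@H](C)[C@H](C)O[Si](C)(C)C(C)(C)C)=CC2=C[C@H](O[Si](C(C)C)(C(C)C)C(C)C)[C@]3(C)OC(C)(C)O[C@@H]3[C@@H]2CO1 | intermediate
31 | (6S,7S,8R,8aS)-3-[(1E,3E,5R,6S)-6-hydroxy-3,5-dimethylhepta-1,3-dien-1-yl]-7,8-(isopropylidenedioxy)-7-methyl-6,7,8,8a-tetrahydro-1H-isochromen-6-ol | C1(/C=C/C(C)=C/[C@@H](C)[C@H](C)O)=CC2=C[C@H](O)[C@]3(C)OC(C)(C)O[C@@H]3[C@@H]2CO1 | intermediate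
32 | (7R,8R,8aS)-3-[(1E,3E,5R,6S)-6-hydroxy-3,5-dimethylhepta-1,3-dien-1-yl]-7,8-(isopropylidenedioxy)-7-methyl-8,8a-dihydro-1H-isochromen-6(7H)-one | C1(/C=C/C(C)=C/[C@@H](C)[C@H](C)O)=CC2=CC(=O)[C@]3(C)OC(C)(C)O[C@@H]3[C@@H]2CO1 | intermediate
33 | (7R,8R,8aS)-5-chloro-3-[(1E,3E,5R,6S)-6-hydroxy-3,5-dimethylhepta-1,3-dien-1-yl]-7,8-(isopropylidenedioxy)-7-methyl-8,8a-dihydro-1H-isochromen-6(7H)-one | C1(/C=C/C(C)=C/[C@@H](C)[C@H](C)O)=CC2=C(Cl)C(=O)[C@]3(C)OC(C)(C)O[C@@H]3[C@@H]2CO1 | intermediate
34 | CNP0536300.1, (7R,8R,8aS)-5-chloro-7,8-dihydroxy-3-[(1E,3E,5R,6S)-6-hydroxy-3,5-dimethylhepta-1,3-dien-1-yl]-7-methyl-8,8a-dihydro-1H-isochromen-6(7H)-one | CC(/C=C/C1=CC2=C(Cl)C(=O)[C@](C)(O)[C@H](O)[C@@H]2CO1)=C\[C@@H](C)[C@H](C)O | target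

**Step count**

Total: 25 steps. Longest linear sequence: 18 steps (steps 1–6, 10–13, 18–25); the mesylate (steps 7–9) and the side-chain enal (steps 14–17) are made in parallel.

**Steps most likely to fail**

1. Step 21 (proposed new method). The alkylidene may be diverted onto the electron-rich enol ether and rest as an unreactive alkoxy carbene, or the cascade may stall after the first ring closure so that turnover stops before ring B forms. The fallback separates the two ring closures and uses only established reactions; it sets out from dienoate 27 and returns at 30. The alkyne of 27 is unmasked with catalytic AgNO3 in aqueous acetone, which spares the ester, to give the terminal-alkyne dienoate F1. Ring-closing enyne metathesis of its 1,6-enyne under ethylene with the same ruthenium catalyst closes ring A alone and gives the 1-vinylcyclohexene ester F2. Takai–Utimoto methylenation of the ester gives the enol ether F3. An ordinary alkene–enol ether ring-closing metathesis between the C4 vinyl group and the C3 methylene then closes ring B and gives 30.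

2. Step 10. The silyloxy group may be lost by beta-elimination from the propargyl/allenyl metal species, or the hindered alpha-quaternary aldehyde may react slowly with eroded anti and facial selectivity. The fallback builds C8/C8a by an auxiliary-controlled aldol reaction; it sets out from aldehyde 8 and returns at 16. 3-[(4-Methoxybenzyl)oxy]propanoic acid is converted (pivaloyl chloride, then the lithiated auxiliary) into the (R)-4-benzyl-N-acyloxazolidinone F4. Its dibutylboron enolate (Bu2BOTf, i-Pr2NEt) adds to 8 in an Evans syn-aldol reaction to give the aldol adduct F5, in which the imide carbonyl is the future C1 and the CH2OPMB arm the future C4a. Acetonide formation as in step 11 gives the acetonide imide F6. LiBH4 removes the auxiliary to give the C1 alcohol F7, and t-BuMe2SiCl gives its TBS ether F8. DDQ removes the PMB group to give the C4a alcohol F9, and Dess–Martin periodinane gives the aldehyde F10. The Ohira–Bestmann reagent (K2CO3, MeOH) gives the terminal alkyne F11, and LiN(SiMe3)2 followed by Me3SiCl returns to 16.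

3. Step 19. The conjugated dienoate may be reduced or isomerised by the low-valent titanium/zinc mixture, conversion may be incomplete, or the acid-labile 2-alkoxytriene may hydrolyse during isolation. The fallback makes the enol ether by cross-coupling instead of carbonyl methylenation; it sets out from alcohol 17 and enal 26 and returns at 28. Transfer vinylation of 17 (butyl vinyl ether, Pd(OCOCF3)2, 4,7-diphenyl-1,10-phenanthroline) gives the vinyl ether F12. Alpha-lithiation with t-BuLi and quenching with Bu3SnCl gives the 1-alkoxyvinylstannane F13. Separately, Takai iodo-olefination of 26 (CrCl2, CHI3) gives the (1E,3E)-dienyl iodide F14. Stille coupling of F13 with F14 (Pd(PPh3)4, CuI, DMF) forms the C3–C9 bond and gives 28.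

**Further compounds**

F1 | step 21 | terminal-alkyne dienoate (27 without the C-silyl group) | C=C[C@H](O[Si](C(C)C)(C(C)C)C(C)C)[C@]1(C)OC(C)(C)O[C@@H]1[C@@H](C#C)COC(=O)/C=C/C(C)=C/[C@@H](C)[C@H](C)O[Si](C)(C)C(C)(C)C
F2 | step 21 | ring A 1-vinylcyclohexene dienoate (C4a=C5 closed, C4 vinyl on C4a) | C=CC1=C[C@H](O[Si](C(C)C)(C(C)C)C(C)C)[C@]2(C)OC(C)(C)O[C@@H]2[C@@H]1COC(=O)/C=C/C(C)=C/[C@@H](C)[C@H](C)O[Si](C)(C)C(C)(C)C
F3 | step 21 | ring A 1-vinylcyclohexene enol ether (F2 with C=O replaced by C=CH2) | C=CC1=C[C@H](O[Si](C(C)C)(C(C)C)C(C)C)[C@]2(C)OC(C)(C)O[C@@H]2[C@@H]1COC(=C)/C=C/C(C)=C/[C@@H](C)[C@H](C)O[Si](C)(C)C(C)(C)C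
F4 | step 10 | (4R)-4-benzyl-3-{3-[(4-methoxybenzyl)oxy]propanoyl}-1,3-oxazolidin-2-one | COc1ccc(COCCC(=O)N2[C@H](Cc3ccccc3)COC2=O)cc1
F5 | step 10 | Evans syn-aldol adduct of 8 and F4 | C=C[C@H](O[Si](C(C)C)(C(C)C)C(C)C)[C@](C)(O[Si](C)(C)C)[C@H](O)[C@@H](COCc1ccc(OC)cc1)C(=O)N1[C@H](Cc2ccccc2)COC1=O
F6 | step 10 | C7/C8 acetonide of the aldol imide | C=C[C@H](O[Si](C(C)C)(C(C)C)C(C)C)[C@]1(C)OC(C)(C)O[C@@H]1[C@@H](COCc1ccc(OC)cc1)C(=O)N1[C@H](Cc2ccccc2)COC1=O
F7 | step 10 | C1 primary alcohol with C4a–OPMB | C=C[C@H](O[Si](C(C)C)(C(C)C)C(C)C)[C@]1(C)OC(C)(C)O[C@@H]1[C@@H](COCc1ccc(OC)cc1)CO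
F8 | step 10 | C1–OTBS ether with C4a–OPMB | C=C[C@H](O[Si](C(C)C)(C(C)C)C(C)C)[C@]1(C)OC(C)(C)O[C@@H]1[C@@H](COCc1ccc(OC)cc1)CO[Si](C)(C)C(C)(C)C
F9 | step 10 | C4a primary alcohol with C1–OTBS | C=C[C@H](O[Si](C(C)C)(C(C)C)C(C)C)[C@]1(C)OC(C)(C)O[C@@H]1[C@@H](CO)CO[Si](C)(C)C(C)(C)C
F10 | step 10 | C4a aldehyde with C1–OTBS | C=C[C@H](O[Si](C(C)C)(C(C)C)C(C)C)[C@]1(C)OC(C)(C)O[C@@H]1[C@@H](C=O)CO[Si](C)(C)C(C)(C)C
F11 | step 10 | terminal alkyne with C1–OTBS (16 without the C-silyl group) | C=C[C@H](O[Si](C(C)C)(C(C)C)C(C)C)[C@]1(C)OC(C)(C)O[C@@H]1[C@@H](C#C)CO[Si](C)(C)C(C)(C)C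
F12 | step 19 | vinyl ether of alcohol 17 | C=C[C@H](O[Si](C(C)C)(C(C)C)C(C)C)[C@]1(C)OC(C)(C)O[C@@H]1[C@@H](C#C[Si](C)(C)C)COC=C
F13 | step 19 | 1-(tributylstannyl)vinyl ether of alcohol 17 | C=C[C@H](O[Si](C(C)C)(C(C)C)C(C)C)[C@]1(C)OC(C)(C)O[C@@H]1[C@@H](C#C[Si](C)(C)C)COC(=C)[Sn](CCCC)(CCCC)CCCC
F14 | step 19 | tert-butyl{[(2S,3R,4E,6E)-7-iodo-3,5-dimethylhepta-4,6-dien-2-yl]oxy}dimethylsilane | I/C=C/C(C)=C/[C@@H](C)[C@H](C)O[Si](C)(C)C(C)(C)C
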